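The benzene ring itself is the disconnection. It carries oxygen on C1, bromine on C3 and the carbinol carbon C7 on C4, and a vinylketene–ynamide benzannulation builds exactly this 1,3,4-pattern if the C3 bromine enters as nitrogen and is exchanged later. In one operation, methyl(vinyl)ketene (from a photochemical Wolff rearrangement) and a terminal ynamide should form C1–C2, C3–C4 and C1–C6 and close the ring as a 3-amido-4-methylphenol. The precursors are 4-diazopent-1-en-3-one and an N-ethynyl carbamate whose nitrogen carries benzyl and benzyloxycarbonyl, so that a single hydrogenolysis frees the aniline. Bromination at C2 and C6, Sandmeyer exchange at C3 and oxidation of C7 through the quinone methide complete the target.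

Key step: step 4

Assumption: benzyl N-benzylcarbamate is taken as a catalogue compound; if it is not, one Schotten–Baumann step from benzylamine and benzyl chloroformate supplies it.
Numbering: C1 is the phenol carbon, C2/C3/C6 carry bromine, C4 carries C7 (the CH2OH carbon), C5 carries H. The target has no stereocentre.

Step 1
Reactants: 1 pent-1-en-3-one
Product: 4 4-diazopent-1-en-3-one, via lithium dienolate 2 (not isolated), via trifluoroacetyl diketone 3 (not isolated)
Conditions: LiN(SiMe3)2 (1.1 equiv), THF, −78 °C; CF3CO2CH2CF3 (1.2 equiv), −78 °C; 5% aq HCl; then MsN3 (1.5 equiv), Et3N (1.5 equiv), H2O (1 equiv), MeCN, 25 °C; product kept cold and used at once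
Reagents that add atoms: methanesulfonyl azide, CS(=O)(=O)N=[N+]=[N-]
Why: Kinetic deprotonation on the ethyl side by the hindered amide base gives cross-conjugated enolate 2, Claisen trifluoroacetylation activates that carbon as diketone 3, and Regitz-type diazo transfer with loss of the trifluoroacetyl group as its N-sulfonyl amide (detrifluoroacetylative diazo transfer, established for alpha,beta-enones) should leave the diazo group on C4 of the pentenone.

Step 2
Reactants: 5 benzyl N-benzylcarbamate; 6 (bromoethynyl)triisopropylsilane
Product: 7 benzyl N-benzyl-N-[(triisopropylsilyl)ethynyl]carbamate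
Conditions: CuSO4·5H2O (10 mol %), 1,10-phenanthroline (20 mol %), K3PO4 (2 equiv), PhMe, 80 °C
Reagents that add atoms: none
Why: Copper-catalysed N-alkynylation of a carbamate with a 1-bromoalkyne (Ullmann-type C(sp)–N coupling) is established for acyclic carbamates, and the bulky silyl cap suppresses homocoupling of the alkyne.

Step 3
Reactants: 7 benzyl N-benzyl-N-[(triisopropylsilyl)ethynyl]carbamate
Product: 8 benzyl N-benzyl-N-ethynylcarbamate
Conditions: Bu4NF (1.1 equiv), wet THF, 0 °C; short filtration through base-washed silica, used promptly
Reagents that add atoms: none
Why: Fluoride-mediated protodesilylation of a silylalkyne should leave the carbamate and the ynamide triple bond untouched at 0 °C.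

Step 4
Reactants: 4 4-diazopent-1-en-3-one; 8 benzyl N-benzyl-N-ethynylcarbamate
Product: 13 benzyl N-benzyl-N-(5-hydroxy-2-methylphenyl)carbamate, via methyl(vinyl)ketene 9 (not isolated), via vinylcyclobutenone 10 (not isolated), via dienylketene 11 (not isolated), via cyclohexa-2,4-dienone 12 (not isolated)
Conditions: 8 (1.2 equiv), hν (254 nm, quartz), degassed CH2Cl2 (0.05 M), 25 °C; then PhMe, 110 °C
Reagents that add atoms: none
Why: Irradiation expels N2 from 4 with 1,2-shift of the vinyl group (photochemical Wolff rearrangement) to give ketene 9; the nucleophilic terminal carbon of ynamide 8 (future C2) attacks the ketene carbonyl carbon (C1) while the nitrogen-bearing carbon (C3) bonds to the ketene alpha carbon (C4), a polarity-matched [2+2] cycloaddition that should give cyclobutenone 10. On heating, 10 should open by conrotatory four-electron electrocyclic cleavage of C1–C4 to dienylketene 11, and a disrotatory six-electron electrocyclization then joins C1 to C6, closing the six-membered carbocycle as dienone 12, which tautomerizes to phenol 13. The closest known reaction type is the Danheiser benzannulation in its second-generation form (alpha-diazo enone plus heteroatom-substituted alkyne, ynamides included). No stereocentre is carried forward, since the quaternary centre of 10 is racemic and is erased on aromatization. The one selectivity needed is regiochemical (nitrogen at C3, not C2), and the polarization of the triple bond by nitrogen secures it; ring opening of 10 is reversible, so the rotamer with the vinyl group cis to the ketenyl carbon is drained into the irreversible ring closure. Dilution, the slow photochemical release of 9 and the excess of 8 should hold back ketene dimerization and attack of the diazo group on the enone.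

Step 5
Reactants: 13 benzyl N-benzyl-N-(5-hydroxy-2-methylphenyl)carbamate
Product: 15 3-amino-4-methylphenol, via 3-(benzylamino)-4-methylphenol 14 (not isolated)
Conditions: H2 (3 atm), Pd(OH)2/C, EtOH, AcOH (1 equiv), 25 °C
Reagents that add atoms: none
Why: Catalytic hydrogenolysis first cleaves the benzyl ester of the carbamate, the carbamic acid loses CO2 to give N-benzylaniline 14, and benzylic C–N hydrogenolysis of this aniline then frees the primary amine, all before any C–Br bond exists.

Step 6
Reactants: 15 3-amino-4-methylphenol
Product: 16 3-amino-2,6-dibromo-4-methylphenol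
Conditions: Br2 (2.0 equiv), AcOH, 10 °C; aq NaHCO3 work-up
Reagents that add atoms: bromine, BrBr
Why: Electrophilic aromatic bromination should stop at the 2,6-dibromide because C2 and C6 are each ortho to OH and ortho or para to NH2, whereas C5 is meta to both donors and C4 is blocked.

Step 7
Reactants: 16 3-amino-2,6-dibromo-4-methylphenol
Product: 18 2,3,6-tribromo-4-methylphenol, via arenediazonium bromide 17 (not isolated)
Conditions: NaNO2 (1.1 equiv), 48% aq HBr, AcOH, 0 °C; then CuBr (1 equiv), 48% aq HBr, 60 °C
Reagents that add atoms: hydrogen bromide, Br
Why: Sandmeyer reaction, in which diazotization in HBr and CuBr-mediated radical bromodediazoniation replace nitrogen by bromine at C3, and azo coupling is excluded because both ortho positions and the para position of the phenol are substituted.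

Step 8
Reactants: 18 2,3,6-tribromo-4-methylphenol
Product: 22 2,3,6-tribromo-4-(hydroxymethyl)phenol, via 4-bromo-4-methylcyclohexadienone 19 (not isolated), via quinone methide 20 (not isolated), via 4-(bromomethyl)phenol 21 (not isolated)
Conditions: Br2 (1.05 equiv), AcOH, 20 → 70 °C, dark; evaporate AcOH and HBr; then NaHCO3 (1.5 equiv), acetone–H2O (1:1), 25 °C; neutral work-up
Reagents that add atoms: water, O
Why: Ipso-bromination of a 4-methylphenol with both ortho positions blocked should put bromine on C4 (dienone 19), loss of HBr gives quinone methide 20 and 1,6-addition of HBr at C7 gives benzyl bromide 21 (the behaviour known for 2,6-dibromo-4-methylphenol, with C5 too deactivated for nuclear substitution), and in the buffered aqueous acetone of the second stage the phenoxide of crude 21 expels bromide again so that the large excess of water adds at C7 in its place (solvolysis of a 4-hydroxybenzyl bromide by elimination–addition).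

Compound list
1 | pent-1-en-3-one | C=CC(=O)CC | starting material
2 | lithium penta-1,3-dien-3-olate (not isolated; enolate geometry not controlled and without consequence) | [Li+].[O-]C(C=C)=CC | intermediate
3 | 1,1,1-trifluoro-3-methylhex-5-ene-2,4-dione (not isolated; racemic, enolizable) | C=CC(=O)C(C)C(=O)C(F)(F)F | intermediate
4 | 4-diazopent-1-en-3-one | C=CC(=O)C(C)=[N+]=[N-] | intermediate
5 | benzyl N-benzylcarbamate | O=C(NCc1ccccc1)OCc1ccccc1 | starting material
6 | (bromoethynyl)triisopropylsilane | CC(C)[Si](C#CBr)(C(C)C)C(C)C | starting material
7 | benzyl N-benzyl-N-[(triisopropylsilyl)ethynyl]carbamate | CC(C)[Si](C#CN(Cc1ccccc1)C(=O)OCc1ccccc1)(C(C)C)C(C)C | intermediate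
8 | benzyl N-benzyl-N-ethynylcarbamate | C#CN(Cc1ccccc1)C(=O)OCc1ccccc1 | intermediate
9 | 2-methylbuta-1,3-dien-1-one, methyl(vinyl)ketene (not isolated) | C=CC(C)=C=O | intermediate
10 | benzyl N-benzyl-N-(4-ethenyl-4-methyl-3-oxocyclobut-1-en-1-yl)carbamate (not isolated; racemic) | C=CC1(C)C(=O)C=C1N(Cc1ccccc1)C(=O)OCc1ccccc1 | intermediate
11 | benzyl N-benzyl-N-[(3E)-4-methyl-1-oxohexa-1,3,5-trien-3-yl]carbamate (not isolated) | O=C=C/C(N(Cc1ccccc1)C(=O)OCc1ccccc1)=C(C)\C=C | intermediate
12 | benzyl N-benzyl-N-(6-methyl-3-oxocyclohexa-1,5-dien-1-yl)carbamate (not isolated) | CC1=CCC(=O)C=C1N(Cc1ccccc1)C(=O)OCc1ccccc1 | intermediate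
13 | benzyl N-benzyl-N-(5-hydroxy-2-methylphenyl)carbamate | Cc1ccc(O)cc1N(Cc1ccccc1)C(=O)OCc1ccccc1 | intermediate
14 | 3-(benzylamino)-4-methylphenol (not isolated) | Cc1ccc(O)cc1NCc1ccccc1 | intermediate
15 | 3-amino-4-methylphenol | Cc1ccc(O)cc1N | intermediate
16 | 3-amino-2,6-dibromo-4-methylphenol | Cc1cc(Br)c(O)c(Br)c1N | intermediate
17 | 2,4-dibromo-3-hydroxy-6-methylbenzenediazonium bromide (not isolated) | Cc1cc(Br)c(O)c(Br)c1[N+]#N.[Br-] | intermediate
18 | 2,3,6-tribromo-4-methylphenol | Cc1cc(Br)c(O)c(Br)c1Br | intermediate
19 | 2,3,4,6-tetrabromo-4-methylcyclohexa-2,5-dien-1-one (not isolated; racemic) | CC1(Br)C=C(Br)C(=O)C(Br)=C1Br | intermediate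
20 | 2,3,6-tribromo-4-methylidenecyclohexa-2,5-dien-1-one (not isolated) | C=C1C=C(Br)C(=O)C(Br)=C1Br | intermediate
21 | 2,3,6-tribromo-4-(bromomethyl)phenol (not isolated; carried crude into the hydrolysis) | BrCc1cc(Br)c(O)c(Br)c1Br | intermediate
22 | 2,3,6-tribromo-4-(hydroxymethyl)phenol | OCc1cc(Br)c(O)c(Br)c1Br | target

Total step count: 8.
Longest linear sequence: 7 steps (steps 2 to 8, from 5 to 22); step 1 is the one-step side branch that supplies 4.

Steps most likely to fail

Step 4. The carbene may undergo 1,2-hydrogen shift from the methyl group instead of vinyl migration. The diazo group may also add to the enone of a second molecule, or the ketene may dimerize or be captured at its C=O before the [2+2] addition, so that little cyclobutenone forms. The fallback makes the same ketene without light and without a diazo compound, by the known 1,4-dehydrochlorination of an alpha,beta-unsaturated acid chloride. Purchased (E)-2-methylbut-2-enoyl chloride F1 is added slowly to ynamide 8 and Et3N in PhMe at 25–40 °C. Gamma-deprotonation of the acylammonium ion should give ketene 9, which is intercepted by 8 as cyclobutenone 10, and heating at 110 °C should convert 10 through 11 and 12 into phenol 13. This fallback sets out from 8 and comes back to the route at 13; it also makes step 1 unnecessary.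

Step 1. The lithium enolate may add in Michael fashion to enone that is not yet deprotonated, so that oligomers form and little enolate is left for acylation. In the fallback, 1 is enolized under soft conditions (Me3SiCl, Et3N, NaI, MeCN, 25 °C) to (Z)-trimethyl(penta-1,3-dien-3-yloxy)silane F2, which is distilled free of enone. Cleavage of the O–Si bond with MeLi in THF at 0 °C should regenerate enolate 2 with no Michael acceptor present, and trifluoroacetylation and diazo transfer then follow as in step 1. This fallback sets out from 1 and comes back to the route at 2.

Step 8. Bromine may be consumed by nuclear substitution at C5 or by a second side-chain bromination, the ipso adduct may revert without eliminating, or the crude benzyl bromide may be lost to condensation before water captures the quinone methide. In the fallback, 18 is acetylated (Ac2O, pyridine, 25 °C) to 2,3,6-tribromo-4-methylphenyl acetate F3, which closes the ionic pathway. Wohl–Ziegler bromination (N-bromosuccinimide, AIBN, PhCF3, 85 °C) should then give 2,3,6-tribromo-4-(bromomethyl)phenyl acetate F4, an isolable and purifiable benzyl bromide. K2CO3 in acetone–H2O at 25 °C cleaves the aryl acetate, the phenoxide expels bromide to quinone methide 20, and water adds to give 22. This fallback sets out from 18 and comes back to the route at 22, replacing step 8.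

Further compounds
F1 | step 4 | (E)-2-methylbut-2-enoyl chloride (tigloyl chloride) | C/C=C(\C)C(Cl)=O
F2 | step 1 | (Z)-trimethyl(penta-1,3-dien-3-yloxy)silane | C=C/C(O[Si](C)(C)C)=C/C
F3 | step 8 | 2,3,6-tribromo-4-methylphenyl acetate | CC(=O)Oc1c(Br)cc(C)c(Br)c1Br
F4 | step 8 | 2,3,6-tribromo-4-(bromomethyl)phenyl acetate | CC(=O)Oc1c(Br)cc(CBr)c(Br)c1Br
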